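**Retrosynthetic overview**

1. Locants are those of the bicyclo[3.3.1]non-2-ene core: ring A = C1–C2–C3–C4–C5–C9, ring B = C1–C8–C7–C6–C5–C9. The feature used is that the methyl-bearing bridgehead C5 (α to C9) is joined through the C4 methylene to the C2=C3 double bond, so C2–C3–C4 is an allyl unit anchored on the other bridgehead C1 with C4 as its free end.
2. Ring A closes last by forming C4–C5: intramolecular palladium π-allyl alkylation of the C5/C9 enolate (carried as its enol silane) by the tertiary allylic carbonate C2(OCO2Me)(CH2OTBS)CH=CH2 on C1. Afterwards C9=O becomes C9–OAc and both CH2OTBS groups become CHO.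
3. The C1 quaternary centre is built on a carvone-type enone of ring B: silyloxyacetyl arm first (ends cis to the C8 side chain), hydroxymethyl second (anti to it); then vinyl Grignard/methyl chloroformate on the arm ketone and 1,4-hydrosilylation of the enone.
4. Ring B is formed first, by amine-catalysed Michael addition/aldol condensation of tert-butyl 3-oxopentanoate with (R,E)-4,8-dimethylnona-2,7-dienal, which sets C8. The enal is (R)-citronellal lengthened by one carbon and dehydrogenated; citronellal itself is saturated, and its C2 must become C8.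

Key step: step 10

Remark: the core locants C1–C9 are used for the same atoms in all intermediates; the enolate of the key step is kept masked as an enol silane because a free enolate next to the carbonate would take over its methoxycarbonyl group by 1,5-transfer before palladium can ionise it.

**Route**

Step 1
Reactants: 1 (R)-citronellal
Product: 3 (R)-4,8-dimethylnon-7-enal, via enol ether 2 (not isolated)
Conditions: MeOCH2PPh3Cl, KOtBu, THF, 0 → 23 °C; then 1 M aq. HCl, THF, 23 °C
Reagents that add atoms: (methoxymethyl)triphenylphosphonium chloride COC[P+](c1ccccc1)(c1ccccc1)c1ccccc1.[Cl-]; water O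
Why: Wittig methoxymethylenation followed by acid hydrolysis of the enol ether is the standard one-carbon homologation of an aldehyde, and the stereocentre is β to the carbonyl group throughout and is not touched.

Step 2
Reactants: 3 (R)-4,8-dimethylnon-7-enal
Product: 4 (R,E)-4,8-dimethylnona-2,7-dienal
Conditions: IBX (1.5 equiv), DMSO/fluorobenzene, 65 °C
Reagents that add atoms: none
Why: IBX dehydrogenation of a saturated aldehyde to the E-enal (oxidation through the enol) is a known one-step desaturation, run with little excess reagent so that the tertiary γ-hydrogen at the stereocentre is left alone.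

Step 3
Reactants: 4 (R,E)-4,8-dimethylnona-2,7-dienal; 5 tert-butyl 3-oxopentanoate
Product: 7 (5R)-2-methyl-5-[(2R)-6-methylhept-5-en-2-yl]cyclohex-2-en-1-one, via Michael adduct 6 (not isolated)
Conditions: (S)-2-{bis[3,5-bis(trifluoromethyl)phenyl](trimethylsilyloxy)methyl}pyrrolidine (10 mol%), toluene, 0 → 23 °C; then TsOH·H2O (20 mol%), toluene, 80 °C
Reagents that add atoms: none
Why: Iminium-ion catalysis (organocatalytic Michael addition, then a Robinson-type aldol condensation): the silyl-protected diarylmethyl group of the amine shields one face of the E-iminium ion, the β-keto ester adds to the β-carbon from the open face and so sets C8 (R in 7) under catalyst control, and acid then brings about aldol condensation, cleavage of the tert-butyl ester and decarboxylation.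

Step 4
Reactants: 7 (5R)-2-methyl-5-[(2R)-6-methylhept-5-en-2-yl]cyclohex-2-en-1-one; 8 (tert-butyldimethylsilyloxy)acetaldehyde
Product: 10 aldol adduct 6-[2-(tert-butyldimethylsilyloxy)-1-hydroxyethyl]-2-methyl-5-[(2R)-6-methylhept-5-en-2-yl]cyclohex-2-en-1-one (mixture at ring C6 and at the carbinol carbon), via lithium enolate 9 (not isolated)
Conditions: LiN(iPr)2 (1.1 equiv), THF, −78 °C; then 8, −78 °C; aq. NH4Cl
Reagents that add atoms: none
Why: Kinetic deprotonation of the enone at the α′-methylene (core C1) and aldol addition at −78 °C; the two new stereocentres are destroyed or reset in steps 5 and 6, so their configuration does not matter.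

Step 5
Reactants: 10 aldol adduct
Product: 11 1,3-diketone 6-[(tert-butyldimethylsilyloxy)acetyl]-2-methyl-5-[(2R)-6-methylhept-5-en-2-yl]cyclohex-2-en-1-one (keto/enol mixture)
Conditions: Dess–Martin periodinane, pyridine, CH2Cl2, 0 → 23 °C
Reagents that add atoms: none
Why: Dess–Martin oxidation converts a β-hydroxy ketone into the 1,3-diketone without cleavage or over-oxidation.

Step 6
Reactants: 11 1,3-diketone
Product: 12 6-(hydroxymethyl) diketone with the hydroxymethyl group trans and the silyloxyacetyl group cis to the side chain on the neighbouring ring carbon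
Conditions: 37% aq. CH2O (5 equiv), KHCO3 (20 mol%), THF, 0 °C
Reagents that add atoms: formaldehyde C=O
Why: Aldol addition of the enolised 1,3-diketone to formaldehyde (hydroxymethylation): in the planar enol the C8 side chain sits pseudoaxial to avoid allylic strain with the acyl group and blocks one face, so formaldehyde should enter C1 anti to it, which sets C1 with the acyl arm cis and the hydroxymethyl arm trans to the C8 substituent.

Step 7
Reactants: 12 6-(hydroxymethyl) diketone
Product: 13 bis-silyl ether of 12 (both primary oxygens as tert-butyldimethylsilyl ethers)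
Conditions: TBSCl, imidazole, DMF, 0 → 23 °C
Reagents that add atoms: tert-butyldimethylsilyl chloride CC(C)(C)[Si](C)(C)Cl
Why: Standard silylation of the primary alcohol, which also removes the possibility of retro-aldol loss of formaldehyde.

Step 8
Reactants: 13 bis-silyl ether; 14 vinylmagnesium bromide
Product: 16 tertiary allylic methyl carbonate on the C1 arm (both C2 epimers; ring enone intact), via bromomagnesium alkoxide 15 (not isolated)
Conditions: CH2=CHMgBr (1.3 equiv), THF, −78 → −40 °C; then ClCO2Me, −78 → 0 °C
Reagents that add atoms: methyl chloroformate COC(=O)Cl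
Why: Grignard 1,2-addition should take the α-silyloxy ketone of the arm rather than the conjugated, α-methylated ring carbonyl, and the magnesium alkoxide is acylated in the same flask before it can undergo retro-aldol cleavage; the configuration at C2 is irrelevant because both epimers give the same allyl complex in step 10.

Step 9
Reactants: 16 tertiary allylic methyl carbonate
Product: 17 dimethylphenylsilyl enol ether of the C9 ketone (C5=C9 double bond; carbonate arm unchanged)
Conditions: [(Ph3P)CuH]6 (3 mol%), PhMe2SiH (1.5 equiv), toluene, 0 → 23 °C; filtration through Florisil under argon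
Reagents that add atoms: dimethylphenylsilane C[SiH](C)c1ccccc1
Why: Copper hydride-catalysed 1,4-hydrosilylation (conjugate reduction) of the enone delivers hydride to C6 and silicon to oxygen, which gives the C5=C9 enol silane regiospecifically and under neutral conditions, so that no free enolate ever meets the neighbouring carbonate.

Step 10
Reactants: 17 dimethylphenylsilyl enol ether
Product: 18 1,2-bis[(tert-butyldimethylsilyloxy)methyl]-5-methyl-8-[(2R)-6-methylhept-5-en-2-yl]bicyclo[3.3.1]non-2-en-9-one
Conditions: Pd(PPh3)4 (10 mol%), THF, 23 → 60 °C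
Reagents that add atoms: none
Why: Zerovalent palladium ionises the tertiary allylic carbonate with loss of CO2 to a cationic η3-allylpalladium complex spanning C2–C3–C4 and methoxide, which removes the silyl group from the enol oxygen so that the C5 enolate appears only once the electrophile exists; this is a Tsuji–Trost allylation of a ketone enolate in its neutral enol silane/allyl carbonate variant, used in the bridging mode known from palladium-catalysed bicycloannulations to bicyclo[3.3.1]nonenones. Ring A (C1–C2–C3–C4–C5–C9) closes by attack of C5 on the unsubstituted terminus C4, a six-membered closure that is endo with respect to the allyl unit (all three allyl carbons end up in the ring) and therefore runs through the η3 isomer with C1 anti on C2; the syn isomer cannot reach C5 and feeds the anti isomer by η3–η1–η3 exchange at C2. The only new stereocentre, C5, is fixed by the tether: the allyl arm is axial on C1 (the C8 side chain being equatorial) and can deliver C4 only to the face of the enolate cis to the C1–C2 bond. Both C2 epimers of 17 converge because the complex changes face through the primary σ-allyl form at C4. Attack at C2 is excluded because it would need a four-membered ring. C- over O-allylation is expected because the six-membered O-allyl enol ether is an allyl vinyl ether that palladium re-ionises, whereas the C4–C5 bond, once formed, stays.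

Step 11
Reactants: 18 bicyclic ketone
Product: 19 the corresponding bicyclo[3.3.1]non-2-en-9-ol with the hydroxyl on the ring B side of C9 (anti to the C2=C3 bridge)
Conditions: NaBH4, MeOH/THF, 0 → 23 °C
Reagents that add atoms: none
Why: Substrate-controlled hydride reduction: NaBH4 should approach the bridging carbonyl over ring A, where C2 and C3 are sp2 and only one pseudoaxial hydrogen (on C4) is in the way, rather than over ring B with its axial hydrogens on C6 and C8, which sets C9 with the hydroxyl on the ring B side as in the target.

Step 12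
Reactants: 19 bicyclic alcohol
Product: 20 C9 acetate of 19
Conditions: Ac2O, DMAP, Et3N, CH2Cl2, 23 → 40 °C
Reagents that add atoms: acetic anhydride CC(=O)OC(C)=O
Why: DMAP-catalysed acylation is the usual way to acetylate a hindered secondary alcohol, and the silyl ethers are inert to it.

Step 13
Reactants: 20 acetate
Product: 21 9-acetoxy-1,2-bis(hydroxymethyl) diol
Conditions: HF·pyridine, pyridine, THF, 0 → 23 °C
Reagents that add atoms: none
Why: Fluoride-mediated desilylation under buffered, slightly acidic conditions removes both primary silyl ethers without hydrolysis or migration of the acetate.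

Step 14
Reactants: 21 diol
Product: 22 (1R,5R,8S,9R)-1,2-diformyl-5-methyl-8-[(2R)-6-methylhept-5-en-2-yl]bicyclo[3.3.1]non-2-en-9-yl acetate (CNP0299929.2)
Conditions: Dess–Martin periodinane, pyridine, CH2Cl2, 0 → 23 °C
Reagents that add atoms: none
Why: Dess–Martin oxidation takes the allylic and the neopentyl primary alcohol to the two aldehydes under buffered conditions, and neither aldehyde has an α-hydrogen that could epimerise.

**Compound list**

1 | (R)-citronellal | O=CC[C@H](C)CCC=C(C)C | starting material
2 | (R)-1-methoxy-4,8-dimethylnona-1,7-diene (E/Z mixture) | COC=CC[C@H](C)CCC=C(C)C | intermediate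
3 | (R)-4,8-dimethylnon-7-enal | O=CCC[C@H](C)CCC=C(C)C | intermediate
4 | (R,E)-4,8-dimethylnona-2,7-dienal | O=C/C=C/[C@H](C)CCC=C(C)C | intermediate
5 | tert-butyl 3-oxopentanoate | CCC(=O)CC(=O)OC(C)(C)C | starting material
6 | tert-butyl (3S,4R)-4,8-dimethyl-3-(2-oxoethyl)-2-propanoylnon-7-enoate (C2 epimers) | CCC(=O)C(C(=O)OC(C)(C)C)[C@@H](CC=O)[C@H](C)CCC=C(C)C | intermediate
7 | (5R)-2-methyl-5-[(2R)-6-methylhept-5-en-2-yl]cyclohex-2-en-1-one | O=C1C(C)=CC[C@@H]([C@H](C)CCC=C(C)C)C1 | intermediate
8 | (tert-butyldimethylsilyloxy)acetaldehyde | O=CCO[Si](C)(C)C(C)(C)C | starting material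
9 | lithium α′-enolate (cross-conjugated dienolate) of 7 | [Li]OC1=C[C@H]([C@H](C)CCC=C(C)C)CC=C1C | intermediate
10 | 6-[2-(tert-butyldimethylsilyloxy)-1-hydroxyethyl]-2-methyl-5-[(2R)-6-methylhept-5-en-2-yl]cyclohex-2-en-1-one (ring C5 as in 7; mixture at C6 and at the carbinol carbon) | O=C1C(C)=CC[C@@H]([C@H](C)CCC=C(C)C)C1C(O)CO[Si](C)(C)C(C)(C)C | intermediate
11 | 6-[(tert-butyldimethylsilyloxy)acetyl]-2-methyl-5-[(2R)-6-methylhept-5-en-2-yl]cyclohex-2-en-1-one (keto/enol mixture) | O=C1C(C)=CC[C@@H]([C@H](C)CCC=C(C)C)C1C(=O)CO[Si](C)(C)C(C)(C)C | intermediate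
12 | 6-(hydroxymethyl) derivative of 11; hydroxymethyl trans, silyloxyacetyl cis to the side chain | O=C1C(C)=CC[C@@H]([C@H](C)CCC=C(C)C)[C@@]1(CO)C(=O)CO[Si](C)(C)C(C)(C)C | intermediate
13 | bis(tert-butyldimethylsilyl) ether of 12 | O=C1C(C)=CC[C@@H]([C@H](C)CCC=C(C)C)[C@@]1(CO[Si](C)(C)C(C)(C)C)C(=O)CO[Si](C)(C)C(C)(C)C | intermediate
14 | vinylmagnesium bromide | C=C[Mg]Br | starting material
15 | bromomagnesium alkoxide of the tertiary vinyl carbinol (C2 epimers) | O=C1C(C)=CC[C@@H]([C@H](C)CCC=C(C)C)[C@@]1(CO[Si](C)(C)C(C)(C)C)C(CO[Si](C)(C)C(C)(C)C)(O[Mg]Br)C=C | intermediate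
16 | ring-B enone carrying on C1 the CH2OTBS group and the arm C(CH2OTBS)(OCO2Me)CH=CH2 (C2 epimers) | O=C1C(C)=CC[C@@H]([C@H](C)CCC=C(C)C)[C@@]1(CO[Si](C)(C)C(C)(C)C)C(CO[Si](C)(C)C(C)(C)C)(OC(=O)OC)C=C | intermediate
17 | dimethylphenylsilyl enol ether (C5=C9) of the saturated ring-B ketone with the same carbonate arm; key-step precursor | C[Si](C)(c1ccccc1)OC1=C(C)CC[C@@H]([C@H](C)CCC=C(C)C)[C@@]1(CO[Si](C)(C)C(C)(C)C)C(CO[Si](C)(C)C(C)(C)C)(OC(=O)OC)C=C | intermediate
18 | 1,2-bis[(tert-butyldimethylsilyloxy)methyl]-5-methyl-8-[(2R)-6-methylhept-5-en-2-yl]bicyclo[3.3.1]non-2-en-9-one (side chain equatorial on ring B, cis to the C1–C2 bond); key-step product | O=C1[C@@]2(C)CC=C(CO[Si](C)(C)C(C)(C)C)[C@]1(CO[Si](C)(C)C(C)(C)C)[C@H]([C@H](C)CCC=C(C)C)CC2 | intermediate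
19 | 9-alcohol of 18, hydroxyl on the ring B side (anti to C2=C3) | O[C@@H]1[C@@]2(C)CC=C(CO[Si](C)(C)C(C)(C)C)[C@]1(CO[Si](C)(C)C(C)(C)C)[C@H]([C@H](C)CCC=C(C)C)CC2 | intermediate
20 | 9-acetate of 19 | CC(=O)O[C@@H]1[C@@]2(C)CC=C(CO[Si](C)(C)C(C)(C)C)[C@]1(CO[Si](C)(C)C(C)(C)C)[C@H]([C@H](C)CCC=C(C)C)CC2 | intermediate
21 | 9-acetoxy-1,2-bis(hydroxymethyl)-5-methyl-8-[(2R)-6-methylhept-5-en-2-yl]bicyclo[3.3.1]non-2-ene | CC(=O)O[C@@H]1[C@@]2(C)CC=C(CO)[C@]1(CO)[C@H]([C@H](C)CCC=C(C)C)CC2 | intermediate
22 | (1R,5R,8S,9R)-1,2-diformyl-5-methyl-8-[(2R)-6-methylhept-5-en-2-yl]bicyclo[3.3.1]non-2-en-9-yl acetate | CC(=O)O[C@@H]1[C@@]2(C)CC=C(C=O)[C@]1(C=O)[C@H]([C@H](C)CCC=C(C)C)CC2 | target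

**Totals**

Total step count: 14. Longest linear sequence: 14 steps, from (R)-citronellal.

**Steps most likely to fail**

First, the key step (step 10). Ionisation may give mainly the allyl isomer with C1 syn on C2, which cannot close. If its exchange through the crowded tertiary σ-allyl form at C2 is slower than loss of a proton from the CH2OTBS group or protodesilylation, diene formation and an uncyclised ketone take over. The fallback sets out from 17 and comes back at 18. It leaves palladium out and ionises the same carbonate with a catalytic silyl triflate (TMSOTf, CH2Cl2, −78 °C) to the free allyl cation. Its charge sits mainly on the tertiary C2, so rotation about C2–C3 is easy. The enol silane then captures the cation at C4 in an SN1′-type Mukaiyama allylation (cation–enol ether cyclisation), with the tether again fixing the face of C5. It makes no new compound (F0).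

Second, the annulation (step 3). The iminium ion of enal 4 can lose its γ-hydrogen reversibly (dienamine formation), which would epimerise the side-chain stereocentre, and the γ-branch may lower facial control at C8. The fallback sets out from 1 and comes back at 7; it uses citronellal itself as the enamine donor, so that its stereocentre stays β to the carbonyl group.
- Michael addition of 1 to methyl vinyl ketone, catalysed by (R)-2-[diphenyl(trimethylsilyloxy)methyl]pyrrolidine with ethyl 3,4-dihydroxybenzoate as co-catalyst, should give (R)-2-[(R)-6-methylhept-5-en-2-yl]-5-oxohexanal F1.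
- LiOH in iPrOH closes it by aldol condensation to (R)-4-[(R)-6-methylhept-5-en-2-yl]cyclohex-2-en-1-one F2.
- KN(SiMe3)2 followed by 2-(phenylsulfonyl)-3-phenyloxaziridine hydroxylates the α′-carbon to the 6-hydroxy enone F3.
- Excess MeLi adds to the carbonyl group to give 2-methyl-5-[(R)-6-methylhept-5-en-2-yl]cyclohex-3-ene-1,2-diol F4.
- Dess–Martin oxidation of the secondary alcohol gives 2-hydroxy-2-methyl-5-[(R)-6-methylhept-5-en-2-yl]cyclohex-3-en-1-one F5.
- SmI2 in THF/MeOH cleaves the tertiary allylic C–O bond next to the ketone, and DBU moves the double bond into conjugation, which gives 7 (a 1,2-carbonyl transposition that also brings in the methyl group).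

Third, the hydroxymethylation (step 6). Under base the aldol is reversible, and the β-hydroxymethyl diketone can lose its acyl group by retro-Claisen cleavage or eliminate to an α-methylene ketone; reversibility can also erode the anti selectivity at C1. The fallback sets out from 11 and comes back at 12. The diketone is converted with TMSCl and Et3N into its trimethylsilyl enol ether F6. This is then hydroxymethylated in a Lewis-acid Mukaiyama aldol reaction with aqueous formaldehyde (Sc(OTf)3, THF/H2O, 0 °C) with no base present; the same pseudoaxial side chain directs the attack.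

**Further compounds**

F0 | step 10 | none | none
F1 | step 3 | (R)-2-[(R)-6-methylhept-5-en-2-yl]-5-oxohexanal | O=C[C@@H]([C@H](C)CCC=C(C)C)CCC(C)=O
F2 | step 3 | (R)-4-[(R)-6-methylhept-5-en-2-yl]cyclohex-2-en-1-one | O=C1C=C[C@@H]([C@H](C)CCC=C(C)C)CC1
F3 | step 3 | 6-hydroxy-4-[(R)-6-methylhept-5-en-2-yl]cyclohex-2-en-1-one (ring C4 as in F2; C6 epimers) | O=C1C=C[C@@H]([C@H](C)CCC=C(C)C)CC1O
F4 | step 3 | 2-methyl-5-[(R)-6-methylhept-5-en-2-yl]cyclohex-3-ene-1,2-diol (ring C5 as in F2; diol epimers) | CC1(O)C=C[C@@H]([C@H](C)CCC=C(C)C)CC1O
F5 | step 3 | 2-hydroxy-2-methyl-5-[(R)-6-methylhept-5-en-2-yl]cyclohex-3-en-1-one (ring C5 as in F2; C2 epimers) | CC1(O)C=C[C@@H]([C@H](C)CCC=C(C)C)CC1=O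
F6 | step 6 | trimethylsilyl enol ether of diketone 11 (ring-oxygen silylated tautomer drawn) | C[Si](C)(C)OC1=C(C(=O)CO[Si](C)(C)C(C)(C)C)[C@H]([C@H](C)CCC=C(C)C)CC=C1C
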